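**Plan**
- Retrosynthesis: the C1 methyl ester is traced back to a silyl-protected CH2OH. The two ring C–O bonds (O–C3 and O–C6) are cut together as a retro-[4+2] of O2, which leaves a (3E,5Z)-diene. C3=C4 is cut by a Julia–Kocienski olefination. The C9/C14 diketone is traced to the ring alkene of dihydro-β-ionone, and C5=C6 to an alkynoate.
- Feature: the 1,2-dioxane (O1, O2, C3, C4, C5, C6) is the 4,5-dihydro form of a 3,6-dihydro-1,2-dioxine, the adduct of O2 with a C3=C4–C5=C6 diene.
- Forward: chain fragment (steps 1–6), sulfone fragment (steps 7–10), union to the open-chain diene (step 11), peroxide ring by photooxygenation (step 12), then alkene reduction, desilylation, oxidation and methylation.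
- Stereochemistry: C2 comes from methyl (S)-3-hydroxy-2-methylpropanoate, whose CH2OH carbon becomes C1. The 5Z alkene comes from syn-carbocupration and the 3E alkene from the olefination. The cis relation of C3 and C6 comes from suprafacial O2 addition to the E,Z diene. The facial sense relative to C2 is only weakly biased and is secured by separation.

Key step: step 12

Remark: open-chain compounds 16, F1, F2 and F6 are named with the natural-product numbering (C1 = ester carbon, C3–C6 = ring carbons, C7–C15 = chain). Chromatographic separability of the two cis adducts of step 12 is assumed.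

**Step 1**
Reactants: 1 dihydro-β-ionone
Product: 3 2-(but-3-yn-1-yl)-1,3,3-trimethylcyclohex-1-ene, via enol phosphate 2 (not isolated)
Conditions: LiN(iPr)2, THF, −78 °C; ClP(O)(OEt)2, −78 °C → rt; then LiN(iPr)2 (2.3 equiv), THF, −78 °C → rt; aq. NH4Cl
Reagents that add atoms: none
Why: Kinetic deprotonation at the methyl group, O-phosphorylation and base-induced elimination of the enol phosphate (methyl ketone to terminal alkyne conversion) should give the alkyne, the hindered tetrasubstituted ring alkene being inert.

**Step 2**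
Reactants: 3 2-(but-3-yn-1-yl)-1,3,3-trimethylcyclohex-1-ene
Product: 4 methyl 5-(2,6,6-trimethylcyclohex-1-en-1-yl)pent-2-ynoate
Conditions: n-BuLi, THF, −78 °C; ClCO2Me, −78 → 0 °C
Reagents that add atoms: methyl chloroformate, COC(=O)Cl
Why: C-Acylation of the lithium acetylide with a chloroformate (acetylide carboxylation) is the standard entry to 2-alkynoates.

**Step 3**
Reactants: 4 methyl 5-(2,6,6-trimethylcyclohex-1-en-1-yl)pent-2-ynoate
Product: 5 methyl (2Z)-3-methyl-5-(2,6,6-trimethylcyclohex-1-en-1-yl)pent-2-enoate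
Conditions: Me2CuLi (from CuI and 2 MeLi), THF, −78 °C; MeOH quench at −78 °C, then aq. NH4Cl
Reagents that add atoms: lithium dimethylcuprate, [Li+].C[Cu-]C
Why: Conjugate syn-carbocupration of the alkynoate puts methyl and copper on the same side, and protonation of the vinylcuprate at −78 °C, before equilibration through the allenoate, should fix the Z geometry that becomes the 5Z alkene.

**Step 4**
Reactants: 5 methyl (2Z)-3-methyl-5-(2,6,6-trimethylcyclohex-1-en-1-yl)pent-2-enoate
Product: 7 methyl (2Z)-3,7,7-trimethyl-6,11-dioxododec-2-enoate, via ozonide 6 (not isolated)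
Conditions: O3, CH2Cl2, −78 °C (Sudan Red 7B end point); then PPh3, −78 °C → rt
Reagents that add atoms: ozone, [O-][O+]=O
Why: Ozonolysis should be chemoselective for the electron-rich tetrasubstituted ring alkene over the electron-poor conjugated enoate, and phosphine reduction of the ozonide unveils both ketones of the later C9/C14 diketone.

**Step 5**
Reactants: 7 methyl (2Z)-3,7,7-trimethyl-6,11-dioxododec-2-enoate
Product: 8 (2Z)-3,7,7-trimethyldodec-2-ene-1,6,11-triol (mixture of carbinol diastereomers)
Conditions: iBu2AlH (excess), CH2Cl2, −78 → 0 °C; aq. KNaC4H4O6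
Reagents that add atoms: none
Why: Exhaustive iBu2AlH reduction takes the enoate to the allylic alcohol by 1,2-reduction with the Z alkene intact and reduces both ketones, so that no ester/ketone differentiation is required; the carbinol centres are inconsequential.

**Step 6**
Reactants: 8 (2Z)-3,7,7-trimethyldodec-2-ene-1,6,11-triol
Product: 9 (2Z)-3,7,7-trimethyl-6,11-dioxododec-2-enal
Conditions: Dess–Martin periodinane (excess), pyridine, CH2Cl2, 0 °C → rt
Reagents that add atoms: none
Why: Buffered Dess–Martin oxidation should return all three carbinols to carbonyl groups in one operation and is mild enough to deliver the Z-enal without isomerisation.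

**Step 7**
Reactants: 10 methyl (2S)-3-hydroxy-2-methylpropanoate
Product: 11 methyl (2S)-3-[(tert-butyldimethylsilyl)oxy]-2-methylpropanoate
Conditions: TBSCl, imidazole, CH2Cl2, 0 °C → rt
Reagents that add atoms: tert-butyldimethylsilyl chloride, CC(C)(C)[Si](C)(C)Cl
Why: Imidazole-mediated silylation of a primary alcohol, with the stereocentre untouched.

**Step 8**
Reactants: 11 methyl (2S)-3-[(tert-butyldimethylsilyl)oxy]-2-methylpropanoate
Product: 12 (2R)-3-[(tert-butyldimethylsilyl)oxy]-2-methylpropan-1-ol
Conditions: iBu2AlH, CH2Cl2, −78 → 0 °C; aq. KNaC4H4O6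
Reagents that add atoms: none
Why: Hydride reduction of the ester to the primary alcohol, with the silyl ether stable and no epimerisation expected at low temperature (the descriptor changes only through priority rules).

**Step 9**
Reactants: 12 (2R)-3-[(tert-butyldimethylsilyl)oxy]-2-methylpropan-1-ol; 13 1-phenyl-1H-tetrazole-5-thiol
Product: 14 5-({(2S)-3-[(tert-butyldimethylsilyl)oxy]-2-methylpropyl}sulfanyl)-1-phenyl-1H-tetrazole
Conditions: PPh3, DIAD, THF, 0 °C → rt
Reagents that add atoms: none
Why: Mitsunobu thioetherification of a primary alcohol with the acidic heteroaryl thiol, at a carbon remote from the stereocentre.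

**Step 10**
Reactants: 14 5-({(2S)-3-[(tert-butyldimethylsilyl)oxy]-2-methylpropyl}sulfanyl)-1-phenyl-1H-tetrazole
Product: 15 5-({(2S)-3-[(tert-butyldimethylsilyl)oxy]-2-methylpropyl}sulfonyl)-1-phenyl-1H-tetrazole
Conditions: 30% aq. H2O2, (NH4)6Mo7O24·4H2O (cat.), EtOH, 0 °C → rt
Reagents that add atoms: hydrogen peroxide, OO
Why: Molybdate-catalysed peroxide oxidation of sulfide to sulfone is the usual preparation of Julia–Kocienski reagents and is tolerated by a primary silyl ether.

**Step 11**
Reactants: 9 (2Z)-3,7,7-trimethyl-6,11-dioxododec-2-enal; 15 5-({(2S)-3-[(tert-butyldimethylsilyl)oxy]-2-methylpropyl}sulfonyl)-1-phenyl-1H-tetrazole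
Product: 16 (2R,3E,5Z)-1-[(tert-butyldimethylsilyl)oxy]-2,6,10,10-tetramethylpentadeca-3,5-diene-9,14-dione
Conditions: 15, KN(SiMe3)2, THF, −78 °C; then 9, −78 °C → rt; aq. NH4Cl
Reagents that add atoms: none
Why: Julia–Kocienski olefination, in which the premetalated tetrazolyl sulfone should add to the aldehyde much faster than to the hindered or the methyl ketone, and Smiles rearrangement with loss of SO2 and the tetrazolone gives the 3E alkene typical of potassium-metalated phenyltetrazolyl sulfones, C2 and the 5Z alkene being untouched.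

**Step 12**
Reactants: 16 (2R,3E,5Z)-1-[(tert-butyldimethylsilyl)oxy]-2,6,10,10-tetramethylpentadeca-3,5-diene-9,14-dione
Product: 17 tert-butyl(dimethyl){(2S)-2-[(3S,6R)-6-(4,4-dimethyl-3,8-dioxononyl)-6-methyl-3,6-dihydro-1,2-dioxin-3-yl]propoxy}silane (C2 branch and C6 methyl cis)
Conditions: O2, tetraphenylporphyrin (cat.), CH2Cl2, −20 °C, visible light (white LED); chromatography to remove the (3R,6S) facial isomer
Reagents that add atoms: dioxygen, O=O
Why: Energy transfer from the triplet porphyrin generates singlet oxygen, which adds across C3 and C6 of the s-cis diene in a concerted suprafacial [4+2] cycloaddition, the closest known reaction type being the sensitised photooxygenation of acyclic 1,3-dienes to 3,6-dihydro-1,2-dioxines. The six-membered peroxide ring closes by this intermolecular [4+2] annulation, both C–O bonds forming in the same event. The relative configuration of C3 and C6 follows from suprafacial addition to the fixed (3E,5Z) geometry, which puts the two outside groups, the C2 branch and the C6 methyl, cis. Their sense relative to C2 is set only by the allylic C2 centre: in the conformer with C2–H eclipsing C3=C4, approach past the methyl group and anti to the siloxymethyl group leads to the required (3S,6R) adduct, a bias expected to be modest, so the facial isomer is to be removed by chromatography. The step needs [4+2] to outrun the ene reaction at the trisubstituted C5=C6 bond, which the E-disubstituted C3 terminus, the single inside CH2 at C6 (s-cis conformer accessible) and an aprotic solvent at low temperature should secure. The ketones are inert to singlet oxygen, the ene-prone cyclohexene is already cleaved, and the low triplet energy of the porphyrin leaves the diene geometry untouched.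

**Step 13**
Reactants: 17 tert-butyl(dimethyl){(2S)-2-[(3S,6R)-6-(4,4-dimethyl-3,8-dioxononyl)-6-methyl-3,6-dihydro-1,2-dioxin-3-yl]propoxy}silane
Product: 18 tert-butyl(dimethyl){(2S)-2-[(3S,6S)-6-(4,4-dimethyl-3,8-dioxononyl)-6-methyl-1,2-dioxan-3-yl]propoxy}silane
Conditions: KO2CN=NCO2K, AcOH, CH2Cl2/MeOH, 0 °C → rt
Reagents that add atoms: none
Why: Diimide reduction transfers H2 to the cis-disubstituted ring alkene in a concerted syn fashion and, unlike catalytic hydrogenation, should leave the O–O bond and the ketones intact (the C6 descriptor changes only through priority rules).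

**Step 14**
Reactants: 18 tert-butyl(dimethyl){(2S)-2-[(3S,6S)-6-(4,4-dimethyl-3,8-dioxononyl)-6-methyl-1,2-dioxan-3-yl]propoxy}silane
Product: 19 (2S)-2-[(3S,6S)-6-(4,4-dimethyl-3,8-dioxononyl)-6-methyl-1,2-dioxan-3-yl]propan-1-ol
Conditions: HF·pyridine, pyridine, THF, 0 °C → rt
Reagents that add atoms: none
Why: Fluoride desilylation under buffered acidic conditions removes the primary silyl ether without the basicity that could start aldol condensation of the 1,6-diketone or Kornblum–DeLaMare-type cleavage of the peroxide.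

**Step 15**
Reactants: 19 (2S)-2-[(3S,6S)-6-(4,4-dimethyl-3,8-dioxononyl)-6-methyl-1,2-dioxan-3-yl]propan-1-ol
Product: 21 (2R)-2-[(3S,6S)-6-(4,4-dimethyl-3,8-dioxononyl)-6-methyl-1,2-dioxan-3-yl]propanoic acid, via aldehyde 20 (not isolated)
Conditions: PhI(OAc)2, TEMPO (cat.), MeCN/H2O, rt
Reagents that add atoms: water, O
Why: Nitroxyl-catalysed oxidation carries the primary alcohol through the aldehyde and its hydrate to the acid under mildly acidic conditions that should spare the peroxide, the ketones and the C2 stereocentre.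

**Step 16**
Reactants: 21 (2R)-2-[(3S,6S)-6-(4,4-dimethyl-3,8-dioxononyl)-6-methyl-1,2-dioxan-3-yl]propanoic acid
Product: 22 diacarperoxide C [methyl (2R)-2-[(3S,6S)-6-(4,4-dimethyl-3,8-dioxononyl)-6-methyl-1,2-dioxan-3-yl]propanoate]
Conditions: Me3SiCHN2, toluene/MeOH, 0 °C
Reagents that add atoms: trimethylsilyldiazomethane, C[Si](C)(C)C=[N+]=[N-]
Why: O-Methylation of the acid with the diazomethane surrogate is a neutral esterification that avoids base at the β-peroxy ester.

**Compound list**
1 | dihydro-β-ionone, 4-(2,6,6-trimethylcyclohex-1-en-1-yl)butan-2-one | CC(=O)CCC1=C(C)CCCC1(C)C | starting material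
2 | diethyl 4-(2,6,6-trimethylcyclohex-1-en-1-yl)but-1-en-2-yl phosphate (enol phosphate) | C=C(CCC1=C(C)CCCC1(C)C)OP(=O)(OCC)OCC | intermediate (not isolated)
3 | 2-(but-3-yn-1-yl)-1,3,3-trimethylcyclohex-1-ene | C#CCCC1=C(C)CCCC1(C)C | intermediate
4 | methyl 5-(2,6,6-trimethylcyclohex-1-en-1-yl)pent-2-ynoate | COC(=O)C#CCCC1=C(C)CCCC1(C)C | intermediate
5 | methyl (2Z)-3-methyl-5-(2,6,6-trimethylcyclohex-1-en-1-yl)pent-2-enoate | COC(=O)/C=C(/C)CCC1=C(C)CCCC1(C)C | intermediate
6 | ozonide of 5, methyl (2Z)-3-methyl-5-(2,2,6-trimethyl-7,8,9-trioxabicyclo[4.2.1]nonan-1-yl)pent-2-enoate (racemic) | COC(=O)/C=C(/C)CCC12OOC(C)(O1)CCCC2(C)C | intermediate (not isolated)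
7 | methyl (2Z)-3,7,7-trimethyl-6,11-dioxododec-2-enoate | COC(=O)/C=C(/C)CCC(=O)C(C)(C)CCCC(C)=O | intermediate
8 | (2Z)-3,7,7-trimethyldodec-2-ene-1,6,11-triol (mixture of diastereomers at C6 and C11) | OC/C=C(/C)CCC(O)C(C)(C)CCCC(C)O | intermediate
9 | (2Z)-3,7,7-trimethyl-6,11-dioxododec-2-enal | O=C/C=C(/C)CCC(=O)C(C)(C)CCCC(C)=O | intermediate
10 | methyl (2S)-3-hydroxy-2-methylpropanoate | COC(=O)[C@@H](C)CO | starting material
11 | methyl (2S)-3-[(tert-butyldimethylsilyl)oxy]-2-methylpropanoate | COC(=O)[C@@H](C)CO[Si](C)(C)C(C)(C)C | intermediate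
12 | (2R)-3-[(tert-butyldimethylsilyl)oxy]-2-methylpropan-1-ol | OC[C@@H](C)CO[Si](C)(C)C(C)(C)C | intermediate
13 | 1-phenyl-1H-tetrazole-5-thiol | SC1=NN=NN1c1ccccc1 | starting material
14 | 5-({(2S)-3-[(tert-butyldimethylsilyl)oxy]-2-methylpropyl}sulfanyl)-1-phenyl-1H-tetrazole | CC(C)(C)[Si](C)(C)OC[C@H](C)CSC1=NN=NN1c1ccccc1 | intermediate
15 | 5-({(2S)-3-[(tert-butyldimethylsilyl)oxy]-2-methylpropyl}sulfonyl)-1-phenyl-1H-tetrazole | CC(C)(C)[Si](C)(C)OC[C@H](C)CS(=O)(=O)C1=NN=NN1c1ccccc1 | intermediate
16 | (2R,3E,5Z)-1-[(tert-butyldimethylsilyl)oxy]-2,6,10,10-tetramethylpentadeca-3,5-diene-9,14-dione | CC(C)(C)[Si](C)(C)OC[C@H](C)/C=C/C=C(/C)CCC(=O)C(C)(C)CCCC(C)=O | intermediate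
17 | tert-butyl(dimethyl){(2S)-2-[(3S,6R)-6-(4,4-dimethyl-3,8-dioxononyl)-6-methyl-3,6-dihydro-1,2-dioxin-3-yl]propoxy}silane | CC(C)(C)[Si](C)(C)OC[C@H](C)[C@@H]1C=C[C@@](C)(CCC(=O)C(C)(C)CCCC(C)=O)OO1 | intermediate
18 | tert-butyl(dimethyl){(2S)-2-[(3S,6S)-6-(4,4-dimethyl-3,8-dioxononyl)-6-methyl-1,2-dioxan-3-yl]propoxy}silane | CC(C)(C)[Si](C)(C)OC[C@H](C)[C@@H]1CC[C@@](C)(CCC(=O)C(C)(C)CCCC(C)=O)OO1 | intermediate
19 | (2S)-2-[(3S,6S)-6-(4,4-dimethyl-3,8-dioxononyl)-6-methyl-1,2-dioxan-3-yl]propan-1-ol | OC[C@H](C)[C@@H]1CC[C@@](C)(CCC(=O)C(C)(C)CCCC(C)=O)OO1 | intermediate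
20 | (2R)-2-[(3S,6S)-6-(4,4-dimethyl-3,8-dioxononyl)-6-methyl-1,2-dioxan-3-yl]propanal | O=C[C@H](C)[C@@H]1CC[C@@](C)(CCC(=O)C(C)(C)CCCC(C)=O)OO1 | intermediate (not isolated)
21 | (2R)-2-[(3S,6S)-6-(4,4-dimethyl-3,8-dioxononyl)-6-methyl-1,2-dioxan-3-yl]propanoic acid | OC(=O)[C@H](C)[C@@H]1CC[C@@](C)(CCC(=O)C(C)(C)CCCC(C)=O)OO1 | intermediate
22 | diacarperoxide C, methyl (2R)-2-[(3S,6S)-6-(4,4-dimethyl-3,8-dioxononyl)-6-methyl-1,2-dioxan-3-yl]propanoate | COC(=O)[C@H](C)[C@@H]1CC[C@@](C)(CCC(=O)C(C)(C)CCCC(C)=O)OO1 | target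

**Step count**
Total: 16 steps. Longest linear sequence: 12 steps (steps 1–6 and 11–16, from dihydro-β-ionone); the sulfone branch is 4 steps (steps 7–10).

**Steps most likely to fail**

Step 12. The allylic C2 centre may discriminate the two diene faces too weakly, and part of the material may be diverted into the ene pathway at C5=C6. The fallback enlarges the group that shields the unwanted face. It sets out from diene 16. Desilylation with HF·pyridine should give the dienol F1, and tritylation (TrCl, pyridine, CH2Cl2) the trityl ether F2. Photooxygenation under the conditions of step 12 should then give the trityl dihydrodioxine F3, in which the bulkier O-substituent shields the face syn to C1 more strongly and supplies a UV chromophore for HPLC removal of the facial isomer. Diimide reduction as in step 13 should give the trityl dioxane F4, and acid-catalysed detritylation (camphorsulfonic acid, MeOH/CH2Cl2, 0 °C) returns to the route at alcohol 19.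

Step 11. Proton transfer from the ketone α-positions or from the γ-position of the Z-enal to the metalated sulfone may erode the 5Z geometry or start aldol condensation of the 1,6-diketone, and the sulfonyl anion may add to the methyl ketone. The fallback keeps both ketones masked as carbinols during the olefination. It sets out from triol 8. Selective allylic oxidation with MnO2 (CH2Cl2, rt) should give the dihydroxy enal F5. Julia–Kocienski olefination with sulfone 15 (KN(SiMe3)2, THF, −78 °C → rt, sulfone anion in slight excess) should give the dienediol F6. Dess–Martin oxidation of the two secondary carbinols returns to the route at diene 16.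

Step 15. If the aldehyde accumulates, epimerisation at C2 or β-elimination of the peroxide oxygen with ring opening may set in. The fallback sets out from silyl ether 18 and omits the separate desilylation. Jones oxidation with hexavalent chromium (CrO3, H2SO4, acetone, 0 °C) cleaves the primary silyl ether and oxidises the liberated alcohol through the aldehyde hydrate in strongly acidic medium, where enolisation is slow. It returns to the route at acid 21 and forms no new compound.

**Further compounds**
F1 | step 12 | (2R,3E,5Z)-1-hydroxy-2,6,10,10-tetramethylpentadeca-3,5-diene-9,14-dione | OC[C@H](C)/C=C/C=C(/C)CCC(=O)C(C)(C)CCCC(C)=O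
F2 | step 12 | (2R,3E,5Z)-2,6,10,10-tetramethyl-1-(trityloxy)pentadeca-3,5-diene-9,14-dione | C(c1ccccc1)(c1ccccc1)(c1ccccc1)OC[C@H](C)/C=C/C=C(/C)CCC(=O)C(C)(C)CCCC(C)=O
F3 | step 12 | trityl ether analogue of 17, (3S,6R)-6-(4,4-dimethyl-3,8-dioxononyl)-6-methyl-3-[(2S)-1-(trityloxy)propan-2-yl]-3,6-dihydro-1,2-dioxine | C(c1ccccc1)(c1ccccc1)(c1ccccc1)OC[C@H](C)[C@@H]1C=C[C@@](C)(CCC(=O)C(C)(C)CCCC(C)=O)OO1
F4 | step 12 | trityl ether analogue of 18, (3S,6S)-6-(4,4-dimethyl-3,8-dioxononyl)-6-methyl-3-[(2S)-1-(trityloxy)propan-2-yl]-1,2-dioxane | C(c1ccccc1)(c1ccccc1)(c1ccccc1)OC[C@H](C)[C@@H]1CC[C@@](C)(CCC(=O)C(C)(C)CCCC(C)=O)OO1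
F5 | step 11 | (2Z)-6,11-dihydroxy-3,7,7-trimethyldodec-2-enal (mixture of carbinol diastereomers) | O=C/C=C(/C)CCC(O)C(C)(C)CCCC(C)O
F6 | step 11 | (2R,3E,5Z)-1-[(tert-butyldimethylsilyl)oxy]-2,6,10,10-tetramethylpentadeca-3,5-diene-9,14-diol (mixture of carbinol diastereomers) | CC(C)(C)[Si](C)(C)OC[C@H](C)/C=C/C=C(/C)CCC(O)C(C)(C)CCCC(C)O
F0 | step 15 | none | none
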